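**Strategy.** The 19-membered ansa lactam is closed late at C5–C6 (ansamycin numbering: C1 amide carbonyl to C15, quinone ring C16–C21). The C6 carbinol next to the C7 oxygen and the C5H2–C4H2–C3H=C2(Me)–C1 amide unit are read as the reductive adduct of an aldehyde and a terminal 1,3-diene. A nickel-catalysed, Et2Zn-promoted diene–aldehyde homoallylation joins C5 to C6, returns the (E)-C2=C3 enamide and sets C6 under chelate control from C7. The precursor is a seco-aldehyde whose trimethoxyanilide carries an (E)-2-methylpenta-2,4-dienoyl group; its 11,15-trans pyran ring comes from an arylzinc and an anomeric sulfone, its C8=C9 alkene from hydrozirconation of an alkyne.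

Key step: step 21

Remark: ansamycin numbering is used throughout, the target is made as its 2-hydroxy-1,4-quinone tautomer, and anhydrous ethyl glyoxylate and (R)-glyceraldehyde acetonide are taken as commercial.

**Step 1**
Reactants: 1 (S)-but-3-yn-2-ol
Product: 2 (S)-but-3-yn-2-yl methanesulfonate
Conditions: MsCl, Et3N, CH2Cl2, −78 to 0 °C
Reagents that add atoms: methanesulfonyl chloride, CS(Cl)(=O)=O
Why: O-sulfonylation (mesylation) does not touch the C–O bond of the carbinol, so the (S) configuration is carried into the leaving group.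

**Step 2**
Reactants: 2 (S)-but-3-yn-2-yl methanesulfonate
Product: 3 (M)-tributyl(buta-1,2-dien-1-yl)stannane
Conditions: Bu3SnH, LiN(i-Pr)2, THF, 0 °C; CuBr·SMe2, −78 °C; then 2
Reagents that add atoms: tributylstannyllithium, [Li][Sn](CCCC)(CCCC)CCCC
Why: the stannylcopper reagent displaces the propargylic mesylate in an anti SN2′ substitution, which turns the (S) centre into the (M) axis of the allene (centre-to-axis chirality transfer).

**Step 3**
Reactants: 3 (M)-tributyl(buta-1,2-dien-1-yl)stannane; 4 ethyl glyoxylate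
Product: 5 ethyl (2R,3S)-2-hydroxy-3-methylpent-4-ynoate
Conditions: BF3·OEt2, CH2Cl2, −78 °C
Reagents that add atoms: none
Why: BF3-promoted SE2′ addition of the allenylstannane runs anti to tin through an open antiperiplanar transition state, so the allene axis sets the methyl-bearing carbon (3S, later C10) and the syn topology sets the carbinol (2R, later C11).

**Step 4**
Reactants: 5 ethyl (2R,3S)-2-hydroxy-3-methylpent-4-ynoate
Product: 6 ethyl (2R,3S)-3-methyl-2-(triisopropylsilyloxy)pent-4-ynoate
Conditions: TIPSOTf, 2,6-lutidine, CH2Cl2, 0 °C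
Reagents that add atoms: triisopropylsilyl trifluoromethanesulfonate, CC(C)[Si](OS(=O)(=O)C(F)(F)F)(C(C)C)C(C)C
Why: silyl triflate silylation of the secondary alcohol installs a bulky non-chelating ether that directs the later addition in the Felkin–Anh sense and is slow to migrate.

**Step 5**
Reactants: 6 ethyl (2R,3S)-3-methyl-2-(triisopropylsilyloxy)pent-4-ynoate
Product: 7 (2R,3S)-3-methyl-2-(triisopropylsilyloxy)pent-4-ynal
Conditions: i-Bu2AlH, CH2Cl2, −78 °C; aqueous tartrate work-up
Reagents that add atoms: none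
Why: at −78 °C the aluminium hemiacetal of the α-silyloxy ester survives until work-up, so the i-Bu2AlH reduction stops at the aldehyde without epimerising the α centre.

**Step 6**
Reactants: 8 (R)-3-bromo-2-methylpropan-1-ol
Product: 9 (R)-(3-bromo-2-methylpropoxy)(tert-butyl)dimethylsilane
Conditions: TBSCl, imidazole, DMF, 25 °C
Reagents that add atoms: tert-butyldimethylsilyl chloride, CC(C)(C)[Si](C)(C)Cl
Why: imidazole-mediated silylation of the primary alcohol does not involve the methyl-bearing centre (later C14).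

**Step 7**
Reactants: 9 (R)-(3-bromo-2-methylpropoxy)(tert-butyl)dimethylsilane; 7 (2R,3S)-3-methyl-2-(triisopropylsilyloxy)pent-4-ynal
Product: 11 (2S,4S,5R,6S)-1-(tert-butyldimethylsilyloxy)-2,6-dimethyl-5-(triisopropylsilyloxy)oct-7-yn-4-ol, via Grignard reagent 10 (not isolated)
Conditions: Mg, THF, 40 °C; then 7 added at −78 °C
Reagents that add atoms: none
Why: Grignard addition to the α-silyloxy aldehyde follows the Felkin–Anh model (C–OTIPS anti to the nucleophile) and should give the 4,5-anti alcohol (4S, later C12), inverse addition at −78 °C letting carbonyl addition outrun deprotonation of the alkyne.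

**Step 8**
Reactants: 11 (2S,4S,5R,6S)-1-(tert-butyldimethylsilyloxy)-2,6-dimethyl-5-(triisopropylsilyloxy)oct-7-yn-4-ol
Product: 12 (2S,4S,5R,6S)-1-(tert-butyldimethylsilyloxy)-4-methoxy-2,6-dimethyl-5-(triisopropylsilyloxy)non-7-yne
Conditions: n-BuLi (2.3 equiv), THF, −78 °C; MeI, DMPU, −78 to 25 °C
Reagents that add atoms: iodomethane, CI
Why: double deprotonation then methylation turns the alkoxide into the C12 methyl ether (Williamson) and the acetylide into the methyl alkyne that carries the future C8 methyl group, the lithium counter-ion and the bulky TIPS group disfavouring 1,2-silyl migration.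

**Step 9**
Reactants: 12 (2S,4S,5R,6S)-1-(tert-butyldimethylsilyloxy)-4-methoxy-2,6-dimethyl-5-(triisopropylsilyloxy)non-7-yne
Product: 13 (2S,4S,5R,6S)-4-methoxy-2,6-dimethylnon-7-yne-1,5-diol
Conditions: Bu4NF, THF, 25 °C
Reagents that add atoms: none
Why: fluoride cleaves both silyl ethers through Si–F bond formation and leaves the methyl ether, the alkyne and all stereocentres untouched.

**Step 10**
Reactants: 13 (2S,4S,5R,6S)-4-methoxy-2,6-dimethylnon-7-yne-1,5-diol
Product: 14 (3S,5S,6R)-5-methoxy-3-methyl-6-[(2S)-pent-3-yn-2-yl]oxan-2-one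
Conditions: TEMPO (10 mol %), PhI(OAc)2 (2.5 equiv), CH2Cl2, 25 °C
Reagents that add atoms: none
Why: the oxoammonium salt oxidises the primary alcohol selectively, the hydroxy aldehyde closes onto the C11 hydroxyl and the six-membered hemiacetal is oxidised on to the δ-lactone (TEMPO oxidative lactonisation).

**Step 11**
Reactants: 14 (3S,5S,6R)-5-methoxy-3-methyl-6-[(2S)-pent-3-yn-2-yl]oxan-2-one
Product: 15 (3S,5S,6R)-5-methoxy-3-methyl-6-[(2S)-pent-3-yn-2-yl]oxan-2-ol (both anomers)
Conditions: i-Bu2AlH, CH2Cl2, −78 °C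
Reagents that add atoms: none
Why: hydride addition to the lactone at −78 °C stops at the aluminium lactolate, which gives the lactol on work-up without enolisation at C14.

**Step 12**
Reactants: 15 (3S,5S,6R)-5-methoxy-3-methyl-6-[(2S)-pent-3-yn-2-yl]oxan-2-ol
Product: 16 (3S,5S,6R)-2-(benzenesulfonyl)-5-methoxy-3-methyl-6-[(2S)-pent-3-yn-2-yl]oxane (both anomers)
Conditions: PhSO2H, CaCl2, CH2Cl2, 25 °C
Reagents that add atoms: benzenesulfinic acid, OS(=O)c1ccccc1
Why: acid-catalysed exchange of the anomeric hydroxyl through the ring oxocarbenium ion gives the anomeric sulfone, a storable oxocarbenium precursor.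

**Step 13**
Reactants: 17 1,2,4-trimethoxybenzene; 16 (3S,5S,6R)-2-(benzenesulfonyl)-5-methoxy-3-methyl-6-[(2S)-pent-3-yn-2-yl]oxane
Product: 20 (2S,3S,5S,6R)-5-methoxy-3-methyl-6-[(2S)-pent-3-yn-2-yl]-2-(2,3,6-trimethoxyphenyl)oxane, via aryllithium 18 (not isolated), via arylzinc bromide 19 (not isolated)
Conditions: 17 (3 equiv), n-BuLi, THF, 0 °C; ZnBr2, 0 to 25 °C; then 16, 25 °C
Reagents that add atoms: none
Why: directed ortho-lithiation between the two flanking methoxy groups fixes the arene position, and zinc-assisted ionisation of the anomeric sulfone lets the arylzinc add axially to the half-chair oxocarbenium ion with the C11 side chain and C12 methoxy group pseudo-equatorial, anti to the pseudo-axial C14 methyl, which should give the 11,15-trans pyran (15S).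

**Step 14**
Reactants: 20 (2S,3S,5S,6R)-5-methoxy-3-methyl-6-[(2S)-pent-3-yn-2-yl]-2-(2,3,6-trimethoxyphenyl)oxane
Product: 21 (2S,3S,5S,6R)-2-(3-iodo-2,5,6-trimethoxyphenyl)-5-methoxy-3-methyl-6-[(2S)-pent-3-yn-2-yl]oxane
Conditions: NIS, MeCN, 0 to 25 °C
Reagents that add atoms: N-iodosuccinimide, O=C1CCC(=O)N1I
Why: electrophilic aromatic iodination goes to the free position that is para to one methoxy group and ortho to another (C20), the most activated site, far faster than any reaction at the alkyne.

**Step 15**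
Reactants: 21 (2S,3S,5S,6R)-2-(3-iodo-2,5,6-trimethoxyphenyl)-5-methoxy-3-methyl-6-[(2S)-pent-3-yn-2-yl]oxane; 22 (R)-2,2-dimethyl-1,3-dioxolane-4-carbaldehyde
Product: 25 (1S,2E,4S)-1-[(4R)-2,2-dimethyl-1,3-dioxolan-4-yl]-4-[(2R,3S,5S,6S)-6-(3-iodo-2,5,6-trimethoxyphenyl)-3-methoxy-5-methyloxan-2-yl]-2-methylpent-2-en-1-ol, via alkenylzirconocene chloride 23 (not isolated), via alkenyl(methyl)zinc 24 (not isolated)
Conditions: Cp2Zr(H)Cl, CH2Cl2, 25 °C; Me2Zn, toluene, −65 °C; (−)-MIB (10 mol %); 22, −30 to 0 °C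
Reagents that add atoms: none
Why: syn hydrozirconation puts zirconium on the less hindered methyl-bearing alkyne carbon and so fixes the (E)-trisubstituted C8=C9 alkene, zirconium-to-zinc transmetalation gives an alkenylzinc, and the amino alcohol ligand delivers it to the Si face of the aldehyde in the sense that the Felkin–Anh preference of the (R)-dioxolane also favours, setting C7 (S).

**Step 16**
Reactants: 25 allylic alcohol (C7 hydroxyl)
Product: 26 4-methoxybenzyl ether of 25 at the C7 oxygen
Conditions: NaH, PMBCl, Bu4NI (cat.), DMF, 0 to 25 °C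
Reagents that add atoms: 4-methoxybenzyl chloride, COc1ccc(CCl)cc1
Why: Williamson etherification of the sodium alkoxide installs a chelating ether on O7, the neighbouring acetonide cannot migrate and the aryl iodide is inert.

**Step 17**
Reactants: 27 acrolein; 28 ethyl 2-(triphenyl-λ5-phosphanylidene)propanoate
Product: 29 ethyl (2E)-2-methylpenta-2,4-dienoate
Conditions: CH2Cl2, 0 to 25 °C
Reagents that add atoms: none
Why: the Wittig reaction of the ester-stabilised ylide is (E)-selective and gives the trisubstituted C2=C3 alkene with the vinyl group intact.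

**Step 18**
Reactants: 29 ethyl (2E)-2-methylpenta-2,4-dienoate
Product: 30 (2E)-2-methylpenta-2,4-dienamide
Conditions: AlMe3, NH4Cl, toluene, 0 to 50 °C
Reagents that add atoms: ammonium chloride, [NH4+].[Cl-] (nitrogen source, delivered as chloro(methyl)aluminium amide, C[Al](N)Cl)
Why: the aluminium amide formed from AlMe3 and NH4Cl converts the ester into the primary amide by addition–elimination at the carbonyl, without conjugate addition to the diene.

**Step 19**
Reactants: 26 aryl iodide PMB ether; 30 (2E)-2-methylpenta-2,4-dienamide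
Product: 31 N-aryl (2E)-2-methylpenta-2,4-dienamide (iodine of 26 replaced by the amide nitrogen at C20)
Conditions: CuI (10 mol %), N,N′-dimethylethane-1,2-diamine (20 mol %), K2CO3, toluene, 110 °C
Reagents that add atoms: none
Why: copper-catalysed Goldberg amidation couples the primary amide nitrogen with the aryl iodide, and copper, unlike palladium, does not trigger a Heck reaction of the diene.

**Step 20**
Reactants: 31 anilide acetonide
Product: 33 seco-aldehyde (C6 aldehyde, C7 PMB ether, C20 dienamide), via diol 32 (not isolated)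
Conditions: AcOH/H2O (4:1), 40 °C; then NaIO4, THF/aq. pH 7 buffer, 0 °C
Reagents that add atoms: none
Why: aqueous acetic acid hydrolyses the terminal acetonide and periodate cleaves the resulting 1,2-diol (glycol cleavage) to the α-alkoxy aldehyde, which erases the temporary centre at C6 and leaves C7 untouched.

**Step 21**
Reactants: 33 seco-aldehyde
Product: 34 macrocyclic lactam with C6 hydroxyl (2E,8E; 6S,7S,10S,11R,12S,14S,15S), C7 PMB ether and trimethoxyarene
Conditions: Ni(acac)2 (20 mol %), Et2Zn (3.5 equiv), THF, 25 °C, 33 added over 12 h to 0.002 M; aq. NH4Cl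
Reagents that add atoms: none
Why: Proposed new method: zerovalent nickel (from Ni(acac)2 and Et2Zn) binds the terminal C4=C5 alkene of the dienamide and the zinc-activated C6 aldehyde and couples them oxidatively to an oxanickelacycle (C5–C6 bond, η3-allyl over C4–C2); ethyl transfer from zinc, β-hydride elimination (ethylene) and C–H reductive elimination at C4 then release the zinc alkoxide with C2=C3 back in conjugation. The closest known reaction type is the nickel-catalysed, Et2Zn- or Et3B-promoted homoallylation of aldehydes with 1,3-dienes, known between two molecules and for closing five- and six-membered rings, but not for a macrocycle or a dienamide. The 19-membered ansa ring closes by end-to-end attack of the diene terminus C5 on the aldehyde carbon, and the (E) geometry of C2=C3 should be carried over because the allyl intermediate keeps the more stable arrangement with the amide carbonyl trans to C4. The new C6 carbinol centre is set by the C7 stereocentre through a Cram chelate in which zinc bridges the aldehyde oxygen and the PMB ether oxygen, so that C5 adds anti to the C8 alkenyl group and gives the 6,7-syn (6S) isomer. The step needs attack at the unsubstituted diene terminus with hydride return to C4, homoallylation in preference to ethyl transfer, and ring closure in preference to oligomerisation; the fully substituted C2, the conjugating amide, the extra Et2Zn that masks the anilide N–H and slow addition at high dilution are meant to secure these.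

**Step 22**
Reactants: 34 macrocyclic C6 alcohol
Product: 35 macrocyclic C6 methyl ether
Conditions: TMSCHN2, aq. HBF4 (cat.), CH2Cl2, 0 °C
Reagents that add atoms: (trimethylsilyl)diazomethane, C[Si](C)(C)C=[N+]=[N-]
Why: acid-activated (trimethylsilyl)diazomethane methylates the only free hydroxyl with retention at C6 and, unlike basic or strongly electrophilic methylating agents, leaves the anilide N–H alone.

**Step 23**
Reactants: 35 macrocyclic C6 methyl ether
Product: 36 17-methoxy-para-quinone with free C7 hydroxyl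
Conditions: (NH4)2Ce(NO3)6 (6 equiv), MeCN/H2O, 0 °C
Reagents that add atoms: water, O
Why: one-electron oxidation of the electron-rich arene, attack of water and loss of methanol give the para-quinone (C18 and C21 carbonyls) with the C17 methoxy kept as a vinylogous ester, and the same oxidant cleaves the PMB ether to free the C7 hydroxyl (oxidative demethylation and oxidative debenzylation).

**Step 24**
Reactants: 36 17-methoxy-para-quinone
Product: 37 CNP0204467.1
Conditions: LiOH, THF/H2O, 0 to 25 °C; then dilute HCl to pH 3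
Reagents that add atoms: lithium hydroxide, [Li+].[OH-]
Why: hydroxide adds to C17 of the vinylogous ester and expels methoxide (addition–elimination), giving the 2-hydroxy-1,4-quinone without touching any stereocentre.

**Compound list**

1 | (S)-but-3-yn-2-ol | C[C@H](O)C#C | starting material
2 | (S)-but-3-yn-2-yl methanesulfonate | C[C@H](OS(C)(=O)=O)C#C | intermediate
3 | (M)-tributyl(buta-1,2-dien-1-yl)stannane | [H]C(C)=[C@@]=C([H])[Sn](CCCC)(CCCC)CCCC | intermediate
4 | ethyl glyoxylate | CCOC(=O)C=O | starting material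
5 | ethyl (2R,3S)-2-hydroxy-3-methylpent-4-ynoate | CCOC(=O)[C@H](O)[C@@H](C)C#C | intermediate
6 | ethyl (2R,3S)-3-methyl-2-(triisopropylsilyloxy)pent-4-ynoate | CCOC(=O)[C@H](O[Si](C(C)C)(C(C)C)C(C)C)[C@@H](C)C#C | intermediate
7 | (2R,3S)-3-methyl-2-(triisopropylsilyloxy)pent-4-ynal | O=C[C@H](O[Si](C(C)C)(C(C)C)C(C)C)[C@@H](C)C#C | intermediate
8 | (R)-3-bromo-2-methylpropan-1-ol | BrC[C@H](C)CO | starting material
9 | (R)-(3-bromo-2-methylpropoxy)(tert-butyl)dimethylsilane | BrC[C@H](C)CO[Si](C)(C)C(C)(C)C | intermediate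
10 | (R)-[3-(tert-butyldimethylsilyloxy)-2-methylpropyl]magnesium bromide | Br[Mg]C[C@H](C)CO[Si](C)(C)C(C)(C)C | intermediate (not isolated)
11 | (2S,4S,5R,6S)-1-(tert-butyldimethylsilyloxy)-2,6-dimethyl-5-(triisopropylsilyloxy)oct-7-yn-4-ol | O[C@H]([C@H](O[Si](C(C)C)(C(C)C)C(C)C)[C@@H](C)C#C)C[C@H](C)CO[Si](C)(C)C(C)(C)C | intermediate
12 | (2S,4S,5R,6S)-1-(tert-butyldimethylsilyloxy)-4-methoxy-2,6-dimethyl-5-(triisopropylsilyloxy)non-7-yne | CO[C@H]([C@H](O[Si](C(C)C)(C(C)C)C(C)C)[C@@H](C)C#CC)C[C@H](C)CO[Si](C)(C)C(C)(C)C | intermediate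
13 | (2S,4S,5R,6S)-4-methoxy-2,6-dimethylnon-7-yne-1,5-diol | CO[C@H]([C@H](O)[C@@H](C)C#CC)C[C@H](C)CO | intermediate
14 | (3S,5S,6R)-5-methoxy-3-methyl-6-[(2S)-pent-3-yn-2-yl]oxan-2-one | CO[C@H]1C[C@H](C)C(=O)O[C@@H]1[C@@H](C)C#CC | intermediate
15 | (3S,5S,6R)-5-methoxy-3-methyl-6-[(2S)-pent-3-yn-2-yl]oxan-2-ol, both anomers | CO[C@H]1C[C@H](C)C(O)O[C@@H]1[C@@H](C)C#CC | intermediate
16 | (3S,5S,6R)-2-(benzenesulfonyl)-5-methoxy-3-methyl-6-[(2S)-pent-3-yn-2-yl]oxane, both anomers | CO[C@H]1C[C@H](C)C(S(=O)(=O)c2ccccc2)O[C@@H]1[C@@H](C)C#CC | intermediate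
17 | 1,2,4-trimethoxybenzene | COc1ccc(OC)c(OC)c1 | starting material
18 | (2,3,6-trimethoxyphenyl)lithium | [Li]c1c(OC)c(OC)ccc1OC | intermediate (not isolated)
19 | (2,3,6-trimethoxyphenyl)zinc bromide | Br[Zn]c1c(OC)c(OC)ccc1OC | intermediate (not isolated)
20 | (2S,3S,5S,6R)-5-methoxy-3-methyl-6-[(2S)-pent-3-yn-2-yl]-2-(2,3,6-trimethoxyphenyl)oxane | CO[C@H]1C[C@H](C)[C@@H](c2c(OC)c(OC)ccc2OC)O[C@@H]1[C@@H](C)C#CC | intermediate
21 | (2S,3S,5S,6R)-2-(3-iodo-2,5,6-trimethoxyphenyl)-5-methoxy-3-methyl-6-[(2S)-pent-3-yn-2-yl]oxane | CO[C@H]1C[C@H](C)[C@@H](c2c(OC)c(OC)cc(I)c2OC)O[C@@H]1[C@@H](C)C#CC | intermediate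
22 | (R)-2,2-dimethyl-1,3-dioxolane-4-carbaldehyde | O=C[C@H]1COC(C)(C)O1 | starting material
23 | chlorobis(cyclopentadienyl)[(E)-alkenyl]zirconium from 21 (Zr on C8) | CO[C@H]1C[C@H](C)[C@@H](c2c(OC)c(OC)cc(I)c2OC)O[C@@H]1[C@@H](C)/C=C(\C)[Zr](Cl)(C1C=CC=C1)C1C=CC=C1 | intermediate (not isolated)
24 | (E)-alkenyl(methyl)zinc from 23 (Zn on C8) | CO[C@H]1C[C@H](C)[C@@H](c2c(OC)c(OC)cc(I)c2OC)O[C@@H]1[C@@H](C)/C=C(\C)[Zn]C | intermediate (not isolated)
25 | (1S,2E,4S)-1-[(4R)-2,2-dimethyl-1,3-dioxolan-4-yl]-4-[(2R,3S,5S,6S)-6-(3-iodo-2,5,6-trimethoxyphenyl)-3-methoxy-5-methyloxan-2-yl]-2-methylpent-2-en-1-ol | CO[C@H]1C[C@H](C)[C@@H](c2c(OC)c(OC)cc(I)c2OC)O[C@@H]1[C@@H](C)/C=C(\C)[C@H](O)[C@H]1COC(C)(C)O1 | intermediate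
26 | 4-methoxybenzyl ether of 25 at the C7 oxygen | CO[C@H]1C[C@H](C)[C@@H](c2c(OC)c(OC)cc(I)c2OC)O[C@@H]1[C@@H](C)/C=C(\C)[C@H](OCc2ccc(OC)cc2)[C@H]1COC(C)(C)O1 | intermediate
27 | acrolein (prop-2-enal) | C=CC=O | starting material
28 | ethyl 2-(triphenyl-λ5-phosphanylidene)propanoate | CCOC(=O)C(C)=P(c1ccccc1)(c1ccccc1)c1ccccc1 | starting material
29 | ethyl (2E)-2-methylpenta-2,4-dienoate | CCOC(=O)/C(C)=C/C=C | intermediate
30 | (2E)-2-methylpenta-2,4-dienamide | NC(=O)/C(C)=C/C=C | intermediate
31 | anilide acetonide: 26 with iodine replaced by NH–CO–C(Me)=CH–CH=CH2 (E) | CO[C@H]1C[C@H](C)[C@@H](c2c(OC)c(OC)cc(NC(=O)/C(C)=C/C=C)c2OC)O[C@@H]1[C@@H](C)/C=C(\C)[C@H](OCc2ccc(OC)cc2)[C@H]1COC(C)(C)O1 | intermediate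
32 | anilide 1,2-diol from hydrolysis of the acetonide of 31 | CO[C@H]1C[C@H](C)[C@@H](c2c(OC)c(OC)cc(NC(=O)/C(C)=C/C=C)c2OC)O[C@@H]1[C@@H](C)/C=C(\C)[C@H](OCc2ccc(OC)cc2)[C@H](O)CO | intermediate (not isolated)
33 | seco-aldehyde: (2S,3E,5S)-hex-3-enal with C7 PMB ether, C8 methyl, the pyran at C10 and the C20 dienamide | CO[C@H]1C[C@H](C)[C@@H](c2c(OC)c(OC)cc(NC(=O)/C(C)=C/C=C)c2OC)O[C@@H]1[C@@H](C)/C=C(\C)[C@H](OCc2ccc(OC)cc2)C=O | intermediate
34 | macrocyclic lactam, C6 hydroxyl (6S), C7 PMB ether, 17,18,21-trimethoxyarene | CO[C@H]1C[C@H](C)[C@@H]2O[C@@H]1[C@@H](C)/C=C(\C)[C@H](OCc3ccc(OC)cc3)[C@@H](O)CC/C=C(\C)C(=O)Nc1cc(OC)c(OC)c2c1OC | intermediate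
35 | macrocyclic lactam, C6 methyl ether, C7 PMB ether, 17,18,21-trimethoxyarene | CO[C@H]1C[C@H](C)[C@@H]2O[C@@H]1[C@@H](C)/C=C(\C)[C@H](OCc3ccc(OC)cc3)[C@@H](OC)CC/C=C(\C)C(=O)Nc1cc(OC)c(OC)c2c1OC | intermediate
36 | 17-O-methyl ether of the target (17-methoxy-18,21-para-quinone, free C7 hydroxyl) | CO[C@H]1C[C@H](C)[C@@H]2O[C@@H]1[C@@H](C)/C=C(\C)[C@H](O)[C@@H](OC)CC/C=C(\C)C(=O)NC1=CC(=O)C(OC)=C2C1=O | intermediate
37 | CNP0204467.1 | CO[C@H]1C[C@H](C)[C@@H]2O[C@@H]1[C@@H](C)/C=C(\C)[C@H](O)[C@@H](OC)CC/C=C(\C)C(=O)NC1=CC(=O)C(O)=C2C1=O | target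

**Totals.** Total step count: 24. Longest linear sequence: 21 steps (steps 1–5, 7–16 and 19–24, from compound 1).

**Steps most likely to fail**

Step 21 (the proposed macrocyclisation). The diene–aldehyde coupling may lose to oligomerisation, to ethyl transfer to the aldehyde, to nickel insertion into the allylic C7–O bond, or to attack on the wrong aldehyde face. The fallback builds C5–C6 between two molecules with chelation control and closes the ring at nitrogen instead. It sets out from 26 and comes back at 35. Acetonide hydrolysis and periodate cleavage as in step 20 should give the aryl iodide aldehyde F1. Addition of but-3-enylmagnesium bromide with MgBr2·OEt2 in CH2Cl2 at −78 °C (Cram chelate through the PMB ether) should give the 6,7-syn homoallylic alcohol F2. NaH and MeI, with no amide yet present, give the C6 methyl ether F3. Cross-metathesis with methacrylamide (second-generation Grubbs catalyst) should give the (E)-primary enamide F4. An intramolecular Goldberg amidation (CuI, N,N′-dimethylethane-1,2-diamine, K2CO3, toluene, 110 °C, high dilution) then closes the lactam to 35.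

Step 15 (alkenylzinc addition). Facial selectivity at C7 may be poor if the ligand and the substrate bias do not reinforce each other as assumed. The fallback sets the centre by reduction instead of by C–C bond formation. It sets out from the C7-epimeric mixture of 25 and comes back at 25. Oxidation with DMP (NaHCO3, CH2Cl2) gives the enone F5, and Zn(BH4)2 in Et2O at −20 °C reduces it under chelation with the dioxolane oxygen, which should give the anti (7S) alcohol 25.

Step 23 (oxidation with (NH4)2Ce(NO3)6). Demethylation may take the ortho pair (C17 and C18) instead of the para pair, or the benzylic C15 position and the allylic alcohol may be over-oxidised. The ortho-quinone is not fatal, since hydrolysis in step 24 should funnel it to the same hydroxyquinone, but over-oxidation is. The fallback separates deprotection from arene oxidation. It sets out from 35 and comes back at 36. DDQ in CH2Cl2/pH 7 buffer removes the PMB group to give the C7 alcohol F6, and PhI(OCOCF3)2 in aqueous MeCN at 0 °C then carries out the oxidative demethylation to 36.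

**Further compounds**

F1 | step 21 | aryl iodide aldehyde: C6 aldehyde with C7 PMB ether | CO[C@H]1C[C@H](C)[C@@H](c2c(OC)c(OC)cc(I)c2OC)O[C@@H]1[C@@H](C)/C=C(\C)[C@H](OCc2ccc(OC)cc2)C=O
F2 | step 21 | 6,7-syn homoallylic alcohol (6S) with terminal C3 alkene | CO[C@H]1C[C@H](C)[C@@H](c2c(OC)c(OC)cc(I)c2OC)O[C@@H]1[C@@H](C)/C=C(\C)[C@H](OCc2ccc(OC)cc2)[C@@H](O)CCC=C
F3 | step 21 | C6 methyl ether of F2 | CO[C@H]1C[C@H](C)[C@@H](c2c(OC)c(OC)cc(I)c2OC)O[C@@H]1[C@@H](C)/C=C(\C)[C@H](OCc2ccc(OC)cc2)[C@@H](OC)CCC=C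
F4 | step 21 | seco (2E)-2-methyl-enamide (primary amide) with aryl iodide | CO[C@H]1C[C@H](C)[C@@H](c2c(OC)c(OC)cc(I)c2OC)O[C@@H]1[C@@H](C)/C=C(\C)[C@H](OCc2ccc(OC)cc2)[C@@H](OC)CC/C=C(\C)C(N)=O
F5 | step 15 | C7 enone with (4R)-dioxolane | CO[C@H]1C[C@H](C)[C@@H](c2c(OC)c(OC)cc(I)c2OC)O[C@@H]1[C@@H](C)/C=C(\C)C(=O)[C@H]1COC(C)(C)O1
F6 | step 23 | macrocyclic lactam with free C7 hydroxyl, C6 methyl ether and trimethoxyarene | CO[C@H]1C[C@H](C)[C@@H]2O[C@@H]1[C@@H](C)/C=C(\C)[C@H](O)[C@@H](OC)CC/C=C(\C)C(=O)Nc1cc(OC)c(OC)c2c1OC
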